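**Retrosynthetic overview**
1. Locants: in each six-membered end group C1 = CMe2, C3 = CH–O, C5 = C–CH3, C6 = ring carbon bearing the chain, and C7/C8 = the first two chain carbons (plain for the bicyclic end, primed for the diol end). Cα is the butenolide carbon next to the lactone C=O.
2. Last skeletal bond: Cα–C8, made from the complete polyene–butenolide α-boronate and a small C6-ethynyl C5,C6-epoxycyclohexan-3-ol. The same palladium operation opens the oxirane, builds the 7-oxabicyclo[2.2.1]heptane, and sets C6 and the E C7=C8 alkene.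
3. Enabling feature: in the 7-oxabicyclo[2.2.1]heptane the ether oxygen links C3 to C6, and C6 is flanked by the tertiary carbinol C5 (OH trans to the bridge) and by C7=C8. This O–C6(C5–OH)–C7=C8 array is an isomer of a C5-hydroxy C6=C7=C8 allene with a free C3–OH, which is the SN2' coupling product of an ethynyl oxirane. Because C1, C5 and Cα bear no hydrogen, the derived C6–C8 π-allyl can only be captured by O3.
4. Boronate half: the butenolide comes from Sonogashira/5-exo-dig lactonisation of a polyenyne with (E)-2,3-dibromoacrylic acid, and the central CH=CH from a Wittig reaction. The diol ring comes from acetylide addition, oxidative transposition and cis-selective reduction. Both carbocycles derive from one silylated (S)-hydroxy enone (from ketoisophorone), and both C6 enyne units from (E)-3-methylpent-2-en-4-yn-1-ol.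
5. Ring order: the carbocycles are bought, then the oxirane (step 6), the butenolide (step 21) and the oxabicycle (step 23) are formed.

Key step: step 23

Assumption: 1, 12, 27 and all named reagents are catalogue chemicals. The tertiary carbinol centre of 15 forms as an epimer mixture, is erased in step 12, and is therefore left undefined. TBS = tert-butyldimethylsilyl.

**Step 1**
Reactants: 1 ketoisophorone (2,6,6-trimethylcyclohex-2-ene-1,4-dione)
Product: 2 (4S)-4-hydroxy-2,6,6-trimethylcyclohex-2-en-1-one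
Conditions: RuCl[(S,S)-TsDPEN](p-cymene) (0.5 mol %), KOH (1 mol %), i-PrOH, rt
Reagents that add atoms: none
Why: Noyori-type asymmetric transfer hydrogenation should reduce only the C4 carbonyl, because the C1 carbonyl is shielded by the gem-dimethyl and C-methyl groups, and the (S,S)-ligand, which reads the alkenyl side like the aryl group of an aryl ketone, should set the S carbinol centre that later becomes C3 and C3'.

**Step 2**
Reactants: 2 (4S)-4-hydroxy-2,6,6-trimethylcyclohex-2-en-1-one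
Product: 3 (4S)-4-(TBS-oxy)-2,6,6-trimethylcyclohex-2-en-1-one
Conditions: TBSCl, imidazole, DMF, rt
Reagents that add atoms: tert-butyldimethylsilyl chloride, CC(C)(C)[Si](C)(C)Cl
Why: Standard imidazole-promoted silylation of a secondary alcohol protects the carbinol centre without touching it.

**Step 3**
Reactants: 3 (4S)-4-(TBS-oxy)-2,6,6-trimethylcyclohex-2-en-1-one
Product: 5 (4R)-4-(TBS-oxy)-2,6,6-trimethylcyclohex-1-en-1-yl trifluoromethanesulfonate, via lithium enolate 4 (not isolated)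
Conditions: LiBH(s-Bu)3, THF, −78 °C; then N-(5-chloropyridin-2-yl)bis(trifluoromethanesulfonimide), −78 → 0 °C
Reagents that add atoms: N-(5-chloropyridin-2-yl)bis(trifluoromethanesulfonimide), FC(F)(F)S(=O)(=O)N(c1ccc(Cl)cn1)S(=O)(=O)C(F)(F)F
Why: Conjugate reduction–enolate trapping: 1,2-attack is blocked by the gem-dimethyl group, so hydride adds to the unsubstituted β-carbon of the α-methyl enone and the single tetrasubstituted enolate 4 is O-sulfonylated regiospecifically.

**Step 4**
Reactants: 5 (4R)-4-(TBS-oxy)-2,6,6-trimethylcyclohex-1-en-1-yl trifluoromethanesulfonate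
Product: 6 methyl (4R)-4-(TBS-oxy)-2,6,6-trimethylcyclohex-1-ene-1-carboxylate
Conditions: Pd(OAc)2 (5 mol %), PPh3 (10 mol %), CO (1 atm), MeOH, Et3N, DMF, 50 °C
Reagents that add atoms: carbon monoxide, [C-]#[O+]; methanol, CO
Why: Palladium-catalysed alkoxycarbonylation of an enol triflate (oxidative addition, CO insertion, methanolysis) is well precedented for hindered 2,6,6-trimethylcyclohexenyl triflates.

**Step 5**
Reactants: 6 methyl (4R)-4-(TBS-oxy)-2,6,6-trimethylcyclohex-1-ene-1-carboxylate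
Product: 7 [(4R)-4-(TBS-oxy)-2,6,6-trimethylcyclohex-1-en-1-yl]methanol
Conditions: i-Bu2AlH, CH2Cl2, −78 → 0 °C; aqueous work-up
Reagents that add atoms: none
Why: 1,2-Reduction of the conjugated ester with i-Bu2AlH gives the allylic alcohol needed as the directing handle for step 6 and leaves the silyl ether intact.

**Step 6**
Reactants: 7 [(4R)-4-(TBS-oxy)-2,6,6-trimethylcyclohex-1-en-1-yl]methanol
Product: 8 [(1R,4S,6R)-4-(TBS-oxy)-2,2,6-trimethyl-7-oxabicyclo[4.1.0]heptan-1-yl]methanol (oxirane oxygen anti to the silyloxy group)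
Conditions: Ti(Oi-Pr)4, D-(−)-diethyl tartrate, t-BuOOH, 4 Å MS, CH2Cl2, −20 °C
Reagents that add atoms: tert-butyl hydroperoxide, CC(C)(C)OO
Why: Sharpless asymmetric epoxidation, which tolerates tetrasubstituted cyclohexenylmethanols, is reagent-controlled, and the D-(−)-tartrate should deliver oxygen to the face anti to the C3 silyloxy group, which sets C5 (R, kept to the end) and the temporary C6 centre.

**Step 7**
Reactants: 8 [(1R,4S,6R)-4-(TBS-oxy)-2,2,6-trimethyl-7-oxabicyclo[4.1.0]heptan-1-yl]methanol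
Product: 9 (1S,4S,6R)-4-(TBS-oxy)-2,2,6-trimethyl-7-oxabicyclo[4.1.0]heptane-1-carbaldehyde
Conditions: n-Pr4N[RuO4] (5 mol %), N-methylmorpholine N-oxide, 4 Å MS, CH2Cl2, rt
Reagents that add atoms: none
Why: Ley–Griffith oxidation is neutral, spares the oxirane and cannot epimerise the aldehyde because its α-carbon is quaternary.

**Step 8**
Reactants: 9 (1S,4S,6R)-4-(TBS-oxy)-2,2,6-trimethyl-7-oxabicyclo[4.1.0]heptane-1-carbaldehyde
Product: 10 (1R,3S,6R)-3-(TBS-oxy)-6-ethynyl-1,5,5-trimethyl-7-oxabicyclo[4.1.0]heptane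
Conditions: dimethyl (1-diazo-2-oxopropyl)phosphonate, K2CO3, MeOH, 0 °C → rt
Reagents that add atoms: dimethyl (1-diazo-2-oxopropyl)phosphonate, COP(=O)(OC)C(=[N+]=[N-])C(C)=O
Why: The Ohira–Bestmann variant of the Seyferth–Gilbert homologation turns the non-enolisable aldehyde into the terminal alkyne under mild carbonate conditions that leave the oxirane and silyl ether untouched.

**Step 9**
Reactants: 10 (1R,3S,6R)-3-(TBS-oxy)-6-ethynyl-1,5,5-trimethyl-7-oxabicyclo[4.1.0]heptane
Product: 11 (1R,3S,6R)-6-ethynyl-1,5,5-trimethyl-7-oxabicyclo[4.1.0]heptan-3-ol (hydroxyl anti to the oxirane oxygen)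
Conditions: n-Bu4NF, THF, 0 °C → rt
Reagents that add atoms: none
Why: Fluoride cleavage of the secondary silyl ether frees the C3 hydroxyl that serves as the internal nucleophile of step 23, while the tetrasubstituted oxirane is inert to fluoride.

**Step 10**
Reactants: 12 (E)-3-methylpent-2-en-4-yn-1-ol
Product: 13 (E)-1-(TBS-oxy)-3-methylpent-2-en-4-yne
Conditions: TBSCl, imidazole, CH2Cl2, rt
Reagents that add atoms: tert-butyldimethylsilyl chloride, CC(C)(C)[Si](C)(C)Cl
Why: Standard silylation masks the primary alcohol so that only the alkyne C–H is metalated in step 11.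

**Step 11**
Reactants: 13 (E)-1-(TBS-oxy)-3-methylpent-2-en-4-yne; 3 (4S)-4-(TBS-oxy)-2,6,6-trimethylcyclohex-2-en-1-one
Product: 15 (4S)-4-(TBS-oxy)-1-[(3E)-5-(TBS-oxy)-3-methylpent-3-en-1-yn-1-yl]-2,6,6-trimethylcyclohex-2-en-1-ol (both C1 epimers), via lithium acetylide 14 (not isolated)
Conditions: 13, n-BuLi, THF, −78 °C; then 3, −78 → 0 °C
Reagents that add atoms: none
Why: 1,2-Addition of a lithium acetylide to a ketone that has no α-hydrogen on either side, as used for related 2,6,6-trimethylcyclohexenones, attaches the C7'–C11' unit, and the new tertiary carbinol centre needs no control because step 12 erases it.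

**Step 12**
Reactants: 15 (4S)-4-(TBS-oxy)-1-[(3E)-5-(TBS-oxy)-3-methylpent-3-en-1-yn-1-yl]-2,6,6-trimethylcyclohex-2-en-1-ol
Product: 16 (6S)-6-(TBS-oxy)-3-[(3E)-5-(TBS-oxy)-3-methylpent-3-en-1-yn-1-yl]-2,4,4-trimethylcyclohex-2-en-1-one
Conditions: C5H5NH[CrO3Cl] (pyridinium chlorochromate), 4 Å MS, CH2Cl2, rt
Reagents that add atoms: pyridinium chlorochromate, [O-][Cr](=O)(=O)Cl.c1cc[nH+]cc1
Why: Babler–Dauben oxidative transposition: the chromate ester of the tertiary allylic alcohol shifts [3,3] across the ring alkene (the alkyne offers no such path) and is oxidised to the enone, which moves oxygen to C4' and the double bond to C5'=C6' without touching C3'.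

**Step 13**
Reactants: 16 (6S)-6-(TBS-oxy)-3-[(3E)-5-(TBS-oxy)-3-methylpent-3-en-1-yn-1-yl]-2,4,4-trimethylcyclohex-2-en-1-one
Product: 17 (6S)-6-(TBS-oxy)-3-[(1E,3E)-5-(TBS-oxy)-3-methylpenta-1,3-dien-1-yl]-2,4,4-trimethylcyclohex-2-en-1-one
Conditions: Zn dust, AcOH, CH2Cl2, 0 °C → rt
Reagents that add atoms: none
Why: Electron-transfer semireduction by zinc in acetic acid is selective for a triple bond conjugated with the enone and has close precedent in 4-oxo-7,8-didehydro end groups, and the crowded Z-dienone relaxes to the E C7'=C8' alkene under the conditions.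

**Step 14**
Reactants: 17 (6S)-6-(TBS-oxy)-3-[(1E,3E)-5-(TBS-oxy)-3-methylpenta-1,3-dien-1-yl]-2,4,4-trimethylcyclohex-2-en-1-one
Product: 18 (1R,6S)-6-(TBS-oxy)-3-[(1E,3E)-5-(TBS-oxy)-3-methylpenta-1,3-dien-1-yl]-2,4,4-trimethylcyclohex-2-en-1-ol (cis)
Conditions: LiBH(s-Bu)3, THF, −78 °C
Reagents that add atoms: none
Why: 1,2-Reduction with a bulky borohydride (the β-carbon is fully substituted, so conjugate addition is disfavoured) should follow the equatorial trajectory, as with 2-substituted cyclohexanones, and give the pseudoaxial C4' alcohol cis to the equatorial C3' silyloxy group (4'R).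

**Step 15**
Reactants: 18 (1R,6S)-6-(TBS-oxy)-3-[(1E,3E)-5-(TBS-oxy)-3-methylpenta-1,3-dien-1-yl]-2,4,4-trimethylcyclohex-2-en-1-ol
Product: 19 (3R,4S)-3,4-bis(TBS-oxy)-1-[(1E,3E)-5-(TBS-oxy)-3-methylpenta-1,3-dien-1-yl]-2,6,6-trimethylcyclohex-1-ene
Conditions: TBSOTf, 2,6-lutidine, CH2Cl2, −78 → 0 °C
Reagents that add atoms: tert-butyldimethylsilyl trifluoromethanesulfonate, CC(C)(C)[Si](C)(C)OS(=O)(=O)C(F)(F)F
Why: A silyl triflate with a hindered pyridine base silylates the hindered allylic alcohol at low temperature without ionising it, and any 1,2-silyl migration in 18 converges on the same product.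

**Step 16**
Reactants: 19 (3R,4S)-3,4-bis(TBS-oxy)-1-[(1E,3E)-5-(TBS-oxy)-3-methylpenta-1,3-dien-1-yl]-2,6,6-trimethylcyclohex-1-ene
Product: 20 (2E,4E)-5-[(3R,4S)-3,4-bis(TBS-oxy)-2,6,6-trimethylcyclohex-1-en-1-yl]-3-methylpenta-2,4-dien-1-ol
Conditions: HF·pyridine, pyridine, THF, 0 °C
Reagents that add atoms: none
Why: Kinetic differentiation of silyl ethers: buffered HF cleaves the unhindered primary allylic ether much faster than the two flanked secondary ones.

**Step 17**
Reactants: 20 (2E,4E)-5-[(3R,4S)-3,4-bis(TBS-oxy)-2,6,6-trimethylcyclohex-1-en-1-yl]-3-methylpenta-2,4-dien-1-ol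
Product: 22 {(2E,4E)-5-[(3R,4S)-3,4-bis(TBS-oxy)-2,6,6-trimethylcyclohex-1-en-1-yl]-3-methylpenta-2,4-dien-1-yl}triphenylphosphonium bromide, via allylic bromide 21 (not isolated)
Conditions: CBr4, PPh3, CH2Cl2, −30 °C; then PPh3, rt
Reagents that add atoms: carbon tetrabromide, BrC(Br)(Br)Br; triphenylphosphine, c1ccc(cc1)P(c1ccccc1)c1ccccc1
Why: Appel bromination under neutral conditions followed by SN2 quaternisation of the labile allylic bromide 21 in the same flask avoids the acidic medium of the direct alcohol-to-phosphonium conversion, which could ionise the C4' silyl ether.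

**Step 18**
Reactants: 12 (E)-3-methylpent-2-en-4-yn-1-ol
Product: 24 (2E,4E)-5-methylhepta-2,4-dien-6-ynal, via enynal 23 (not isolated)
Conditions: MnO2, Ph3P=CHCHO (1 equiv), toluene, rt → 70 °C
Reagents that add atoms: (triphenylphosphoranylidene)acetaldehyde, O=CC=P(c1ccccc1)(c1ccccc1)c1ccccc1
Why: Tandem oxidation–Wittig process: MnO2 oxidises the allylic alcohol and the volatile enynal 23 is trapped at once by the stabilised formylmethylene ylide, which gives the E alkene.

**Step 19**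
Reactants: 22 the phosphonium bromide of step 17; 24 (2E,4E)-5-methylhepta-2,4-dien-6-ynal
Product: 26 (3R,4S)-3,4-bis(TBS-oxy)-1-[(1E,3E,5E,7E,9E)-3,10-dimethyldodeca-1,3,5,7,9-pentaen-11-yn-1-yl]-2,6,6-trimethylcyclohex-1-ene, via ylide 25 (not isolated)
Conditions: NaN(SiMe3)2, THF, −78 °C; then 24, −78 → 0 °C; then I2 (1 mol %), CH2Cl2, daylight, rt
Reagents that add atoms: none
Why: Wittig olefination of a semistabilised polyenyl ylide with an enal, the classical way to join carotenoid halves, forms the central disubstituted alkene, and iodine-catalysed equilibration converts the Z portion into the favoured all-E isomer.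

**Step 20**
Reactants: 27 propiolic acid
Product: 28 (E)-2,3-dibromoacrylic acid (β-bromine cis to the carboxyl group)
Conditions: Br2, CHCl3, 0 °C → rt, dark
Reagents that add atoms: bromine, BrBr
Why: Electrophilic anti addition of bromine to the alkyne gives the E dibromide, in which the β-bromine is cis to the carboxyl group as required for lactonisation in step 21.

**Step 21**
Reactants: 26 the pentaenynyl cyclohexene of step 19; 28 (E)-2,3-dibromoacrylic acid
Product: 30 (5Z)-5-{(2E,4E,6E,8E,10E)-11-[(3R,4S)-3,4-bis(TBS-oxy)-2,6,6-trimethylcyclohex-1-en-1-yl]-2,9-dimethylundeca-2,4,6,8,10-pentaen-1-ylidene}-3-bromofuran-2(5H)-one, via bromoenynoic acid 29 (not isolated)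
Conditions: Pd(PPh3)4 (5 mol %), CuI (10 mol %), Et3N, MeCN/THF, rt, dark; 28 in slight excess
Reagents that add atoms: none
Why: Tandem Sonogashira coupling–lactonisation of a β-haloacrylic acid whose halogen is cis to the carboxyl group: the more electrophilic β-C–Br bond couples first, and the carboxylate of 29 then adds anti to the metal-activated triple bond in a 5-exo-dig closure that gives the Z-ylidenebutenolide and keeps the α-bromine.

**Step 22**
Reactants: 30 the α-bromo ylidenebutenolide of step 21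
Product: 31 the corresponding 3-(4,4,5,5-tetramethyl-1,3,2-dioxaborolan-2-yl)furan-2(5H)-one (Br of 30 replaced by the pinacol boronate)
Conditions: B2pin2, PdCl2(dppf) (5 mol %), KOAc, 1,4-dioxane, 65 °C, dark
Reagents that add atoms: bis(pinacolato)diboron, CC1(C)OB(OC1(C)C)B1OC(C)(C)C(C)(C)O1
Why: Miyaura borylation of an alkenyl bromide with the weak base KOAc, which suppresses Suzuki homocoupling and spares the lactone, converts the α-bromide into the nucleophilic partner for step 23.

**Step 23**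
Reactants: 31 the butenolide α-boronate of step 22; 11 (1R,3S,6R)-6-ethynyl-1,5,5-trimethyl-7-oxabicyclo[4.1.0]heptan-3-ol
Product: 33 the 3',4'-bis(TBS) ether of the target, via vinylallene diol 32 (not isolated)
Conditions: Pd(PPh3)4 (8 mol %), PhCO2H (20 mol %), 1,4-dioxane/H2O (20:1), degassed, dark, 25 °C, then 60 °C
Reagents that add atoms: none
Why: Proposed new method: Pd(PPh3)4 should open the ethynyl oxirane of 11 by anti SN2' oxidative addition, the palladium-bound C5 alkoxide should take the alkenyl group from boronate 31 without added base, and reductive elimination forms the Cα–C8 bond to give vinylallene 32 with the butenolide on the face of the C3 hydroxyl, after which benzoic acid turns zerovalent palladium into H–Pd–O2CPh, which adds to the allene (H to C7) to give a C6–C7–C8 π-allyl that the C3 hydroxyl traps at C6. The closest known reaction types are the palladium-catalysed anti-selective coupling of propargylic oxiranes with boronic acids to 2,3-allenols and the Pd(PPh3)4/PhCO2H hydroalkoxylation of allenes, whereas their merger, the butenolide boronate as partner and the transannular closure are new. Ring closure: the single C6–O bond closes both five-membered ether rings (O–C3–C2–C1–C6 and O–C3–C4–C5–C6) of the 7-oxabicyclo[2.2.1]heptane in a 5-exo attack on the allyl terminus that leaves C7=C8 exocyclic. Stereocontrol: C3 and C5 are carried over from 11 (the C5–O bond is never broken), the only new centre C6 is fixed by the tether because O3 can reach C6 from one face only, trans to the C5 hydroxyl, and the axial chirality of 32 places palladium on the opposite face in the less crowded syn π-allyl, so that anti attack is matched and gives the E C7=C8 alkene. Selectivity: the strained propargylic oxirane and then the allene are the most reactive π-systems toward zerovalent palladium and H–Pd, so the polyene and silyl ethers should stay untouched, β-hydride elimination is impossible because C1, C5 and Cα carry no hydrogen, the C5 hydroxyl lies on the palladium face and cannot attack anti, and any allylic benzoate formed at C8 re-ionises, which funnels the material to 33.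

**Step 24**
Reactants: 33 the 3',4'-bis(TBS) ether of the target
Product: 34 target, (5Z)-5-{(2E,4E,6E,8E,10E)-11-[(3R,4S)-3,4-dihydroxy-2,6,6-trimethylcyclohex-1-en-1-yl]-2,9-dimethylundeca-2,4,6,8,10-pentaen-1-ylidene}-3-{(E)-2-[(1R,2R,4S)-2-hydroxy-2,6,6-trimethyl-7-oxabicyclo[2.2.1]heptan-1-yl]ethenyl}furan-2(5H)-one
Conditions: n-Bu4NF/AcOH (1:1), THF, 0 °C → rt, dark
Reagents that add atoms: none
Why: Acetic acid-buffered fluoride removes both secondary silyl ethers under nearly neutral conditions, which protects the base-sensitive ylidenebutenolide, the acid-sensitive C4' allylic alcohol and the tertiary allylic ether.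

**Compound list**
1 | ketoisophorone | CC1=CC(=O)CC(C)(C)C1=O | starting material
2 | (4S)-4-hydroxy-2,6,6-trimethylcyclohex-2-en-1-one | CC1=C[C@@H](O)CC(C)(C)C1=O | intermediate
3 | (4S)-4-(TBS-oxy)-2,6,6-trimethylcyclohex-2-en-1-one | CC1=C[C@@H](O[Si](C)(C)C(C)(C)C)CC(C)(C)C1=O | intermediate
4 | lithium (4R)-4-(TBS-oxy)-2,6,6-trimethylcyclohex-1-en-1-olate | [Li+].[O-]C1=C(C)C[C@@H](O[Si](C)(C)C(C)(C)C)CC1(C)C | intermediate
5 | (4R)-4-(TBS-oxy)-2,6,6-trimethylcyclohex-1-en-1-yl triflate | CC1=C(OS(=O)(=O)C(F)(F)F)C(C)(C)C[C@H](O[Si](C)(C)C(C)(C)C)C1 | intermediate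
6 | methyl (4R)-4-(TBS-oxy)-2,6,6-trimethylcyclohex-1-ene-1-carboxylate | COC(=O)C1=C(C)C[C@@H](O[Si](C)(C)C(C)(C)C)CC1(C)C | intermediate
7 | [(4R)-4-(TBS-oxy)-2,6,6-trimethylcyclohex-1-en-1-yl]methanol | OCC1=C(C)C[C@@H](O[Si](C)(C)C(C)(C)C)CC1(C)C | intermediate
8 | [(1R,4S,6R)-4-(TBS-oxy)-2,2,6-trimethyl-7-oxabicyclo[4.1.0]heptan-1-yl]methanol | OC[C@@]12O[C@]1(C)C[C@@H](O[Si](C)(C)C(C)(C)C)CC2(C)C | intermediate
9 | (1S,4S,6R)-4-(TBS-oxy)-2,2,6-trimethyl-7-oxabicyclo[4.1.0]heptane-1-carbaldehyde | O=C[C@@]12O[C@]1(C)C[C@@H](O[Si](C)(C)C(C)(C)C)CC2(C)C | intermediate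
10 | (1R,3S,6R)-3-(TBS-oxy)-6-ethynyl-1,5,5-trimethyl-7-oxabicyclo[4.1.0]heptane | C#C[C@@]12O[C@]1(C)C[C@@H](O[Si](C)(C)C(C)(C)C)CC2(C)C | intermediate
11 | (1R,3S,6R)-6-ethynyl-1,5,5-trimethyl-7-oxabicyclo[4.1.0]heptan-3-ol | C#C[C@@]12O[C@]1(C)C[C@@H](O)CC2(C)C | intermediate
12 | (E)-3-methylpent-2-en-4-yn-1-ol | C#C/C(C)=C/CO | starting material
13 | (E)-1-(TBS-oxy)-3-methylpent-2-en-4-yne | C#C/C(C)=C/CO[Si](C)(C)C(C)(C)C | intermediate
14 | lithium acetylide of 13 | [Li]C#C/C(C)=C/CO[Si](C)(C)C(C)(C)C | intermediate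
15 | (4S)-4-(TBS-oxy)-1-[(3E)-5-(TBS-oxy)-3-methylpent-3-en-1-yn-1-yl]-2,6,6-trimethylcyclohex-2-en-1-ol (C1 epimers) | CC1=C[C@@H](O[Si](C)(C)C(C)(C)C)CC(C)(C)C1(O)C#C/C(C)=C/CO[Si](C)(C)C(C)(C)C | intermediate
16 | (6S)-6-(TBS-oxy)-3-[(3E)-5-(TBS-oxy)-3-methylpent-3-en-1-yn-1-yl]-2,4,4-trimethylcyclohex-2-en-1-one | CC1=C(C#C/C(C)=C/CO[Si](C)(C)C(C)(C)C)C(C)(C)C[C@H](O[Si](C)(C)C(C)(C)C)C1=O | intermediate
17 | (6S)-6-(TBS-oxy)-3-[(1E,3E)-5-(TBS-oxy)-3-methylpenta-1,3-dien-1-yl]-2,4,4-trimethylcyclohex-2-en-1-one | CC1=C(/C=C/C(C)=C/CO[Si](C)(C)C(C)(C)C)C(C)(C)C[C@H](O[Si](C)(C)C(C)(C)C)C1=O | intermediate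
18 | (1R,6S)-cis alcohol from 17 | CC1=C(/C=C/C(C)=C/CO[Si](C)(C)C(C)(C)C)C(C)(C)C[C@H](O[Si](C)(C)C(C)(C)C)[C@@H]1O | intermediate
19 | tris(TBS) ether, (3R,4S) ring | CC1=C(/C=C/C(C)=C/CO[Si](C)(C)C(C)(C)C)C(C)(C)C[C@H](O[Si](C)(C)C(C)(C)C)[C@@H]1O[Si](C)(C)C(C)(C)C | intermediate
20 | (2E,4E)-5-[(3R,4S)-3,4-bis(TBS-oxy)-2,6,6-trimethylcyclohex-1-en-1-yl]-3-methylpenta-2,4-dien-1-ol | CC1=C(/C=C/C(C)=C/CO)C(C)(C)C[C@H](O[Si](C)(C)C(C)(C)C)[C@@H]1O[Si](C)(C)C(C)(C)C | intermediate
21 | allylic bromide from 20 | CC1=C(/C=C/C(C)=C/CBr)C(C)(C)C[C@H](O[Si](C)(C)C(C)(C)C)[C@@H]1O[Si](C)(C)C(C)(C)C | intermediate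
22 | triphenylphosphonium bromide from 21 | CC1=C(/C=C/C(C)=C/C[P+](c2ccccc2)(c2ccccc2)c2ccccc2)C(C)(C)C[C@H](O[Si](C)(C)C(C)(C)C)[C@@H]1O[Si](C)(C)C(C)(C)C.[Br-] | intermediate
23 | (E)-3-methylpent-2-en-4-ynal | C#C/C(C)=C/C=O | intermediate
24 | (2E,4E)-5-methylhepta-2,4-dien-6-ynal | C#C/C(C)=C/C=C/C=O | intermediate
25 | ylide from 22 | CC1=C(/C=C/C(C)=C/C=P(c2ccccc2)(c2ccccc2)c2ccccc2)C(C)(C)C[C@H](O[Si](C)(C)C(C)(C)C)[C@@H]1O[Si](C)(C)C(C)(C)C | intermediate
26 | (3R,4S)-3,4-bis(TBS-oxy)-1-[(1E,3E,5E,7E,9E)-3,10-dimethyldodeca-1,3,5,7,9-pentaen-11-yn-1-yl]-2,6,6-trimethylcyclohex-1-ene | CC1=C(/C=C/C(C)=C/C=C/C=C/C=C(C)/C#C)C(C)(C)C[C@H](O[Si](C)(C)C(C)(C)C)[C@@H]1O[Si](C)(C)C(C)(C)C | intermediate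
27 | propiolic acid | C#CC(=O)O | starting material
28 | (E)-2,3-dibromoacrylic acid | OC(=O)/C(Br)=C\Br | intermediate
29 | (2E)-2-bromo-2-en-4-ynoic acid formed from 26 and 28 (carboxyl cis to the alkynyl group) | CC1=C(/C=C/C(C)=C/C=C/C=C/C=C(C)/C#C/C=C(/Br)C(=O)O)C(C)(C)C[C@H](O[Si](C)(C)C(C)(C)C)[C@@H]1O[Si](C)(C)C(C)(C)C | intermediate
30 | α-bromo (5Z)-ylidenebutenolide, bis(TBS) | CC1=C(/C=C/C(C)=C/C=C/C=C/C=C(C)/C=C2C=C(Br)C(=O)O/2)C(C)(C)C[C@H](O[Si](C)(C)C(C)(C)C)[C@@H]1O[Si](C)(C)C(C)(C)C | intermediate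
31 | α-(pinacolboryl) (5Z)-ylidenebutenolide, bis(TBS) | CC1=C(/C=C/C(C)=C/C=C/C=C/C=C(C)/C=C2C=C(B3OC(C)(C)C(C)(C)O3)C(=O)O/2)C(C)(C)C[C@H](O[Si](C)(C)C(C)(C)C)[C@@H]1O[Si](C)(C)C(C)(C)C | intermediate
32 | vinylallene diol: butenolide Cα bears CH=C=[(2R,4S)-2,4-dihydroxy-2,6,6-trimethylcyclohexylidene], allene axis R | CC1=C(/C=C/C(C)=C/C=C/C=C/C=C(C)/C=C2C=C(C([H])=[C@@]=C3C(C)(C)C[C@H](O)C[C@@]3(C)O)C(=O)O/2)C(C)(C)C[C@H](O[Si](C)(C)C(C)(C)C)[C@@H]1O[Si](C)(C)C(C)(C)C | intermediate
33 | 3',4'-bis(TBS) ether of the target | CC1=C(/C=C/C(C)=C/C=C/C=C/C=C(C)/C=C2C=C(/C=C/[C@@]34O[C@@H](CC3(C)C)C[C@@]4(C)O)C(=O)O/2)C(C)(C)C[C@H](O[Si](C)(C)C(C)(C)C)[C@@H]1O[Si](C)(C)C(C)(C)C | intermediate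
34 | target CNP0216838.1 | CC1=C(/C=C/C(C)=C/C=C/C=C/C=C(C)/C=C2C=C(/C=C/[C@@]34O[C@@H](CC3(C)C)C[C@@]4(C)O)C(=O)O/2)C(C)(C)C[C@H](O)[C@@H]1O | target

**Totals**
Total step count: 24.
Longest linear sequence: 14 steps (1, 2, 11–17, 19, 21–24).

**Three steps most likely to fail**

1. Step 23 (proposed new method).
 - Protodeboronation of the electron-poor alkenyl boronate may outrun transmetalation.
 - The cascade may stall at the allene stage.
 - The C5 hydroxyl may close onto C8 to form a dihydrofuran.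
 - H–Pd may scramble polyene geometry.
 - The fallback sets out from 11 and 30 and comes back at 33, using known chemistry only. Compound 11 would be isomerised with catalytic camphorsulfonic acid in CH2Cl2 at 0 °C to (1S,2R,4S)-1-ethynyl-2,6,6-trimethyl-7-oxabicyclo[2.2.1]heptan-2-ol F1. This is the known acid-induced transannular opening of a 3-hydroxy-5,6-epoxide by the C3 hydroxyl. Palladium-catalysed hydrostannation (n-Bu3SnH, PdCl2(PPh3)2, THF, 0 °C) would give (1R,2R,4S)-2,6,6-trimethyl-1-[(E)-2-(tributylstannyl)ethenyl]-7-oxabicyclo[2.2.1]heptan-2-ol F2. Stille coupling of F2 with bromide 30 (Pd2(dba)3·CHCl3, AsPh3, DMF, rt) would then give 33.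

2. Step 22.
 - Homocoupling, loss of boron during purification and thermal geometric isomerisation of the long polyene at 65 °C may erode the material.
 - The fallback sets out from 24 and 28 and comes back at 31. Compound 24 would first be joined with 28 under the conditions of step 21 to give (2E,4E,6Z)-6-(4-bromo-5-oxofuran-2(5H)-ylidene)-5-methylhexa-2,4-dienal F3. This small compound would be borylated (B2pin2, PdCl2(dppf), KOAc) to (2E,4E,6Z)-5-methyl-6-[5-oxo-4-(4,4,5,5-tetramethyl-1,3,2-dioxaborolan-2-yl)furan-2(5H)-ylidene]hexa-2,4-dienal F4. Wittig reaction of F4 with ylide 25 (from 22) would give 31, so that the full polyene never meets the borylation conditions.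

3. Step 14.
 - Poor facial selectivity of hydride delivery, or competing conjugate reduction of the dienone, may occur.
 - The fallback sets out from 17 and comes back at 18. Luche reduction (NaBH4, CeCl3·7H2O, MeOH, −20 °C), which prefers axial attack, would give the trans alcohol (1S,6S)-6-(TBS-oxy)-3-[(1E,3E)-5-(TBS-oxy)-3-methylpenta-1,3-dien-1-yl]-2,4,4-trimethylcyclohex-2-en-1-ol F5. Mitsunobu inversion with 4-nitrobenzoic acid (PPh3, diisopropyl azodicarboxylate, THF) would give the cis (1R,6S)-cyclohex-2-en-1-yl 4-nitrobenzoate F6. Methanolysis (K2CO3, MeOH) would give 18.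

**Further compounds**
F1 | step 23 | (1S,2R,4S)-1-ethynyl-2,6,6-trimethyl-7-oxabicyclo[2.2.1]heptan-2-ol | C#C[C@@]12O[C@@H](CC1(C)C)C[C@@]2(C)O
F2 | step 23 | (1R,2R,4S)-2,6,6-trimethyl-1-[(E)-2-(tributylstannyl)ethenyl]-7-oxabicyclo[2.2.1]heptan-2-ol | CCCC[Sn](CCCC)(CCCC)/C=C/[C@@]12O[C@@H](CC1(C)C)C[C@@]2(C)O
F3 | step 22 | (2E,4E,6Z)-6-(4-bromo-5-oxofuran-2(5H)-ylidene)-5-methylhexa-2,4-dienal | O=C/C=C/C=C(C)/C=C1C=C(Br)C(=O)O/1
F4 | step 22 | (2E,4E,6Z)-5-methyl-6-[5-oxo-4-(4,4,5,5-tetramethyl-1,3,2-dioxaborolan-2-yl)furan-2(5H)-ylidene]hexa-2,4-dienal | O=C/C=C/C=C(C)/C=C1C=C(B2OC(C)(C)C(C)(C)O2)C(=O)O/1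
F5 | step 14 | (1S,6S)-6-(TBS-oxy)-3-[(1E,3E)-5-(TBS-oxy)-3-methylpenta-1,3-dien-1-yl]-2,4,4-trimethylcyclohex-2-en-1-ol | CC1=C(/C=C/C(C)=C/CO[Si](C)(C)C(C)(C)C)C(C)(C)C[C@H](O[Si](C)(C)C(C)(C)C)[C@H]1O
F6 | step 14 | (1R,6S)-6-(TBS-oxy)-3-[(1E,3E)-5-(TBS-oxy)-3-methylpenta-1,3-dien-1-yl]-2,4,4-trimethylcyclohex-2-en-1-yl 4-nitrobenzoate | CC1=C(/C=C/C(C)=C/CO[Si](C)(C)C(C)(C)C)C(C)(C)C[C@H](O[Si](C)(C)C(C)(C)C)[C@@H]1OC(=O)c2ccc(cc2)[N+](=O)[O-]
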